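**Retrosynthetic overview**

1. The target 16 is two identical (2R,3S)-flavan-3-ol units. The interflavan bond C4(upper)–C6(lower) is cut last (Friedel–Crafts union of a C4-oxygenated, 3-O-acetylated unit with ring A of a second unit), so one monomer, 11, supplies both halves.
2. 11 comes from flav-2-ene 9 by asymmetric syn-hydroboration of the C2=C3 enol ether, which sets C2 and C3 (2,3-trans).
3. 9 comes from ketone 2 and dibromide 6 in one pot: C3–C4 by enolate C-benzylation, then O1–C8a by CuI-catalysed enolate O-arylation, a [3+3] annulation that closes the pyran ring.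
4. Enabling feature: O1 and C3 both sit on C2, the carbon that carries ring B, so O1–C2–C3 is the ambident enolate of an aryl methyl ketone. C4 (benzylic) and C8a (ortho aryl carbon) are 1,3-related through C4a on ring A and can both carry bromide; the 7-oxygen is meta to C8a and does not interfere.
5. Ring order: rings A and B are bought; the pyran ring is formed in step 5 and appears twice in 16 (upper and lower unit); the last C–C bond joins the two units.

Key step: step 5

Remark: flavan numbering is used (O1, C2 bearing ring B, C3, C4, C4a, C5–C8, C8a; ring A is the benzo ring). The facial sense of the hydroboration in step 6 is assumed by analogy with 1-arylcycloalkenes.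

**Route**

Step 1
Reactants: 1 3',4'-dihydroxyacetophenone
Product: 2 3',4'-bis(benzyloxy)acetophenone
Conditions: BnBr (2.3 equiv), K2CO3, DMF, 60 °C
Reagents that add atoms: benzyl bromide BrCc1ccccc1
Why: Williamson etherification of both phenols under carbonate conditions should proceed without C-alkylation of the ketone, giving protecting groups that survive every later step and fall together at the end.

Step 2
Reactants: 3 2-bromo-4-hydroxybenzaldehyde
Product: 4 4-(benzyloxy)-2-bromobenzaldehyde
Conditions: BnBr (1.1 equiv), K2CO3, DMF, rt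
Reagents that add atoms: benzyl bromide BrCc1ccccc1
Why: Williamson etherification of the phenol, which is acidified by the para formyl group, should be clean.

Step 3
Reactants: 4 4-(benzyloxy)-2-bromobenzaldehyde
Product: 5 [4-(benzyloxy)-2-bromophenyl]methanol
Conditions: NaBH4, MeOH–THF, 0 °C
Reagents that add atoms: none
Why: Borohydride reduction of the aldehyde leaves the aryl bromide and the benzyl ether untouched.

Step 4
Reactants: 5 [4-(benzyloxy)-2-bromophenyl]methanol
Product: 6 4-(benzyloxy)-2-bromo-1-(bromomethyl)benzene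
Conditions: PBr3, CH2Cl2, 0 °C; used crude
Reagents that add atoms: phosphorus tribromide BrP(Br)Br
Why: Bromination of the benzylic alcohol through its phosphite ester (SN2) should be fast at 0 °C, and the para-alkoxybenzylic bromide is used at once because it is labile.

Step 5
Reactants: 2 3',4'-bis(benzyloxy)acetophenone, 6 4-(benzyloxy)-2-bromo-1-(bromomethyl)benzene
Product: 9 7-(benzyloxy)-2-[3,4-bis(benzyloxy)phenyl]-4H-chromene, via lithium enolate 7 (not isolated), via bromo ketone 8 (not isolated)
Conditions: 2 (1.5 equiv), LiN(SiMe3)2, THF, −78 °C; 6, −78 → 0 °C; then CuI (10 mol %), 1,10-phenanthroline (20 mol %), Cs2CO3, DMF, 110 °C; one pot, no work-up between the two events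
Reagents that add atoms: none
Why: The lithium enolate 7 displaces the benzylic bromide of 6 by SN2 (the aryl C–Br bond is inert to it), forming C3–C4 in ketone 8; Cs2CO3 then regenerates the (Z)-enolate of 8, whose oxygen is arylated at the ortho carbon in an Ullmann-type cycle at monovalent copper (oxidative addition of the aryl bromide, C–O reductive elimination), forming O1–C8a. The closest known reaction type is the CuI-catalysed domino C-benzylation/O-arylation of 1,3-dicarbonyl enolates with 2-bromobenzyl bromides to 4H-chromenes, together with the CuI-catalysed intramolecular O-arylation of simple ketone enolates used for benzofurans. The pyran ring closes in the second event as a six-membered ring by intramolecular enolate O-arylation (oxygen onto the aryl carbon, formally 6-exo); the alternative C-arylation would give a benzocyclobutene and is excluded by ring size. No stereocentre is formed, because C2 and C3 leave the step as the enol ether double bond that step 6 uses to set both. The step needs C- over O-benzylation and mono- over dialkylation (lithium counter-ion in THF, soft benzylic bromide, enolate in excess, a single enolisable position), benzylic over aryl bromide in the first event (SN2 only at the sp3 carbon) and O- over C-arylation in the second.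

Step 6
Reactants: 9 7-(benzyloxy)-2-[3,4-bis(benzyloxy)phenyl]-4H-chromene
Product: 11 (2R,3S)-7,3',4'-tri-O-benzylfisetinidol, via organoborane 10 (not isolated)
Conditions: IpcBH2 [monoisopinocampheylborane from (+)-α-pinene], THF, −25 °C; then NaOH, H2O2, 0 °C → rt; recrystallisation
Reagents that add atoms: hydrogen peroxide OO
Why: Asymmetric hydroboration–oxidation adds H and B syn across the C2=C3 enol ether with boron at C3 (β to O1, away from the aryl-bearing C2), so oxidation with retention should give the 2,3-trans alcohol, and the isopinocampheyl group selects the face that by analogy with 1-arylcycloalkenes should lead to the (2R,3S) series.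

Step 7
Reactants: 11 (2R,3S)-7,3',4'-tri-O-benzylfisetinidol
Product: 12 (2R,3S,4S)-7,3',4'-tri-O-benzyl-4β-(2-ethoxyethoxy)fisetinidol
Conditions: DDQ (2 equiv), 2-ethoxyethanol, CH2Cl2, rt
Reagents that add atoms: 2-ethoxyethanol CCOCCO
Why: Benzylic oxidation–etherification: DDQ abstracts hydride from C4, which is activated by the para 7-benzyloxy group and the ortho ring oxygen of ring A, and the alcohol traps the cation mainly from the β face anti to the 2-aryl group; the C4 configuration is erased again in step 9, so a mixture of C4 epimers is acceptable.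

Step 8
Reactants: 12 (2R,3S,4S)-7,3',4'-tri-O-benzyl-4β-(2-ethoxyethoxy)fisetinidol
Product: 13 3-O-acetyl-7,3',4'-tri-O-benzyl-4β-(2-ethoxyethoxy)fisetinidol
Conditions: Ac2O, pyridine, DMAP (cat.), CH2Cl2, rt
Reagents that add atoms: acetic anhydride CC(=O)OC(C)=O
Why: Acylation of the secondary 3-hydroxyl installs the participating group that controls C4 in the next step.

Step 9
Reactants: 13 3-O-acetyl-7,3',4'-tri-O-benzyl-4β-(2-ethoxyethoxy)fisetinidol, 11 (2R,3S)-7,3',4'-tri-O-benzylfisetinidol
Product: 14 3-O-acetyl (upper unit) 7,3',4'-tri-O-benzyl (both units) derivative of the target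
Conditions: 11 (4 equiv), Me3SiOTf (0.2 equiv), CH2Cl2, −78 → −30 °C
Reagents that add atoms: none
Why: Friedel–Crafts alkylation: Me3SiOTf ionises the C4 ether to the benzylic cation, the 3-acetoxy group shields its β face by participation, and C6 of ring A of 11 (para to O1, ortho to the 7-benzyloxy group, less hindered than C8) should attack from the α face and set C4 trans to C3, while the excess of 11 suppresses self-condensation of 13.

Step 10
Reactants: 14 3-O-acetyl (upper unit) 7,3',4'-tri-O-benzyl (both units) derivative of the target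
Product: 15 7,3',4'-tri-O-benzyl (both units) derivative of the target
Conditions: NaOMe (cat.), MeOH–THF, rt → 40 °C
Reagents that add atoms: none
Why: Transesterification (Zemplén-type methanolysis) removes the acetate without touching the benzyl ethers or any stereocentre.

Step 11
Reactants: 15 7,3',4'-tri-O-benzyl (both units) derivative of the target
Product: 16 target
Conditions: H2 (1 atm), Pd(OH)2/C, THF–MeOH–H2O, rt
Reagents that add atoms: none
Why: Heterogeneous hydrogenolysis cleaves the six O-benzyl bonds under neutral conditions that should leave the acid-labile interflavan bond, the pyran C2–O1 bonds and all five stereocentres untouched.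

**Compound list**

1 | 3',4'-dihydroxyacetophenone | CC(=O)c1ccc(O)c(O)c1 | starting material
2 | 3',4'-bis(benzyloxy)acetophenone | CC(=O)c1ccc(OCc2ccccc2)c(OCc2ccccc2)c1 | intermediate
3 | 2-bromo-4-hydroxybenzaldehyde | O=Cc1ccc(O)cc1Br | starting material
4 | 4-(benzyloxy)-2-bromobenzaldehyde | O=Cc1ccc(OCc2ccccc2)cc1Br | intermediate
5 | [4-(benzyloxy)-2-bromophenyl]methanol | OCc1ccc(OCc2ccccc2)cc1Br | intermediate
6 | 4-(benzyloxy)-2-bromo-1-(bromomethyl)benzene | BrCc1ccc(OCc2ccccc2)cc1Br | intermediate
7 | lithium 1-[3,4-bis(benzyloxy)phenyl]ethen-1-olate (lithium enolate of 2; not isolated) | [Li]OC(=C)c1ccc(OCc2ccccc2)c(OCc2ccccc2)c1 | intermediate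
8 | 3-[4-(benzyloxy)-2-bromophenyl]-1-[3,4-bis(benzyloxy)phenyl]propan-1-one (not isolated) | O=C(CCc1ccc(OCc2ccccc2)cc1Br)c1ccc(OCc2ccccc2)c(OCc2ccccc2)c1 | intermediate
9 | 7-(benzyloxy)-2-[3,4-bis(benzyloxy)phenyl]-4H-chromene (7,3',4'-tri-O-benzylflav-2-ene) | C1=C(c2ccc(OCc3ccccc3)c(OCc3ccccc3)c2)Oc2cc(OCc3ccccc3)ccc2C1 | intermediate
10 | (isopinocampheyl)[7,3',4'-tris(benzyloxy)flavan-3-yl]borane; (2S)-flavan, boron on C3 trans to the 2-aryl group (same spatial arrangement as in 11), isopinocampheyl group (1R,2S,3R,5R); not isolated | C[C@@H]1[C@H]2C[C@H](C2(C)C)C[C@H]1B[C@H]1Cc2ccc(OCc3ccccc3)cc2O[C@@H]1c1ccc(OCc2ccccc2)c(OCc2ccccc2)c1 | intermediate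
11 | (2R,3S)-7-(benzyloxy)-2-[3,4-bis(benzyloxy)phenyl]chroman-3-ol (7,3',4'-tri-O-benzylfisetinidol, 2,3-trans) | O[C@H]1Cc2ccc(OCc3ccccc3)cc2O[C@@H]1c1ccc(OCc2ccccc2)c(OCc2ccccc2)c1 | intermediate
12 | (2R,3S,4S)-7-(benzyloxy)-2-[3,4-bis(benzyloxy)phenyl]-4-(2-ethoxyethoxy)chroman-3-ol (2,3-trans, 4β-ether, 3,4-cis) | C(c1ccccc1)Oc1ccc2c(c1)O[C@H](c1ccc(OCc3ccccc3)c(OCc3ccccc3)c1)[C@@H](O)[C@H]2OCCOCC | intermediate
13 | 3-O-acetate of 12 (2,3-trans, 4β-ether) | C(c1ccccc1)Oc1ccc2c(c1)O[C@H](c1ccc(OCc3ccccc3)c(OCc3ccccc3)c1)[C@@H](OC(C)=O)[C@H]2OCCOCC | intermediate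
14 | 3-O-acetyl (upper unit) 7,3',4'-tri-O-benzyl (both units) derivative of the target; both units 2,3-trans with the configuration of 11 at C2 and C3, upper unit 3,4-trans (aryl at C4 α) | C(c1ccccc1)Oc1ccc2c(c1)O[C@H](c1ccc(OCc3ccccc3)c(OCc3ccccc3)c1)[C@@H](OC(C)=O)[C@@H]2c1cc2c(cc1OCc1ccccc1)O[C@H](c1ccc(OCc3ccccc3)c(OCc3ccccc3)c1)[C@@H](O)C2 | intermediate
15 | 7,3',4'-tri-O-benzyl (both units) derivative of the target; stereochemistry as in 14 | C(c1ccccc1)Oc1ccc2c(c1)O[C@H](c1ccc(OCc3ccccc3)c(OCc3ccccc3)c1)[C@@H](O)[C@@H]2c1cc2c(cc1OCc1ccccc1)O[C@H](c1ccc(OCc3ccccc3)c(OCc3ccccc3)c1)[C@@H](O)C2 | intermediate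
16 | target; both units (2R,3S), upper unit C4 (R), all-trans upper pyran ring | Oc1ccc2c(c1)O[C@H](c1ccc(O)c(O)c1)[C@@H](O)[C@@H]2c1cc2c(cc1O)O[C@H](c1ccc(O)c(O)c1)[C@@H](O)C2 | target

**Step count and risks**

Total steps: 11. Longest linear sequence: 10 steps (3 → 4 → 5 → 6 → 9 → 11 → 12 → 13 → 14 → 15 → 16).

Step 5. The first event may over-alkylate (proton exchange between enolate 7 and ketone 8, then a second benzylation). The non-stabilised enolate of 8 may also fail to enter the copper cycle fast enough, so that aldol condensation or protodebromination wins. The enol ether 9 may be lost by hydrolysis on acidic work-up. Fallback, setting out from 2 and 6: the alkylation is run alone and ketone 8 is isolated. Its aryl bromide is converted to the phenol by hydroxylation at zerovalent palladium (Pd2(dba)3, tBuXPhos, KOH, dioxane–water), giving 3-[4-(benzyloxy)-2-hydroxyphenyl]-1-[3,4-bis(benzyloxy)phenyl]propan-1-one F1. Acid-catalysed cyclodehydration of F1 (TsOH cat., toluene, water removal) through the cyclic hemiketal then gives the flav-2-ene, and the route is rejoined at 9.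

Step 6. The reagent may discriminate the two faces of this aryl enol ether poorly, and the β-alkoxyborane 10 may eliminate with opening of the pyran ring before oxidation. Fallback, setting out from 9: hydroboration with BH3·SMe2 at 0 °C and immediate oxidation should give the racemic 2,3-trans alcohol, that is 11 together with its enantiomer (2S,3R)-7,3',4'-tri-O-benzylfisetinidol F2. Esterification of the mixture with (S)-2-methoxy-2-phenylacetic acid (DCC, DMAP) gives the diastereomeric esters, the (S)-O-methylmandelate of 11 F3 and the (S)-O-methylmandelate of the enantiomer F4. These are separated by crystallisation or chromatography, and hydrolysis of F3 (LiOH, THF–water) rejoins the route at 11.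

Step 9. The benzyl-protected resorcinol-type ring A of 11 may be too weak a nucleophile. The cation from 13 would then be consumed by self-condensation to oligomers or by O-alkylation of the 3-hydroxyl, and C6/C8 regiocontrol could erode. Fallback, setting out from 11 and 13: hydrogenolysis of 11 (H2, Pd(OH)2/C) gives free (−)-fisetinidol F5, whose phenolic ring A is far more nucleophilic. F5 (excess) is condensed with 13 (BF3·OEt2, dioxane–CH2Cl2, 0 °C) to give the 3-O-acetyl-7,3',4'-tri-O-benzyl (upper unit) derivative of the target, F6. Methanolysis of the acetate (NaOMe cat., MeOH) gives the 7,3',4'-tri-O-benzyl (upper unit) derivative of the target, F7, and hydrogenolysis of F7 rejoins the route at 16.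

**Further compounds**

F1 | step 5 | 3-[4-(benzyloxy)-2-hydroxyphenyl]-1-[3,4-bis(benzyloxy)phenyl]propan-1-one | O=C(CCc1ccc(OCc2ccccc2)cc1O)c1ccc(OCc2ccccc2)c(OCc2ccccc2)c1
F2 | step 6 | (2S,3R)-7,3',4'-tri-O-benzylfisetinidol (enantiomer of 11) | O[C@@H]1Cc2ccc(OCc3ccccc3)cc2O[C@H]1c1ccc(OCc2ccccc2)c(OCc2ccccc2)c1
F3 | step 6 | (S)-2-methoxy-2-phenylacetate of 11 | CO[C@@H](c1ccccc1)C(=O)O[C@H]1Cc2ccc(OCc3ccccc3)cc2O[C@@H]1c1ccc(OCc2ccccc2)c(OCc2ccccc2)c1
F4 | step 6 | (S)-2-methoxy-2-phenylacetate of F2 | CO[C@@H](c1ccccc1)C(=O)O[C@@H]1Cc2ccc(OCc3ccccc3)cc2O[C@H]1c1ccc(OCc2ccccc2)c(OCc2ccccc2)c1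
F5 | step 9 | (−)-fisetinidol, (2R,3S) | O[C@H]1Cc2ccc(O)cc2O[C@@H]1c1ccc(O)c(O)c1
F6 | step 9 | 3-O-acetyl-7,3',4'-tri-O-benzyl (upper unit) derivative of the target | C(c1ccccc1)Oc1ccc2c(c1)O[C@H](c1ccc(OCc3ccccc3)c(OCc3ccccc3)c1)[C@@H](OC(C)=O)[C@@H]2c1cc2c(cc1O)O[C@H](c1ccc(O)c(O)c1)[C@@H](O)C2
F7 | step 9 | 7,3',4'-tri-O-benzyl (upper unit) derivative of the target | C(c1ccccc1)Oc1ccc2c(c1)O[C@H](c1ccc(OCc3ccccc3)c(OCc3ccccc3)c1)[C@@H](O)[C@@H]2c1cc2c(cc1O)O[C@H](c1ccc(O)c(O)c1)[C@@H](O)C2
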